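Compound numbers (1–26) are those of the steps below. Atom labels C1–C15 follow the elemane numbering of the target 26: ring carbons C5–C10, vinyl C1=C2 and methyl C14 on C10, C4(=C3)–C15 on C5, lactone O6–C12(=O)–C11(=C13)–C7, acyloxy group on C8. "Top face" means the face of the C10 vinyl group. TBS = tert-butyldimethylsilyl, TBDPS = tert-butyldiphenylsilyl.

## Analysis of the target

Compound 26 is an elemane-type sesquiterpene lactone: a cyclohexane (C5–C10) fused trans at C6–C7 to an α-methylene-γ-butyrolactone. C10 is quaternary (C14 methyl, C1=C2 vinyl), C5 carries the 3-hydroxyprop-1-en-2-yl group, and O8 is acylated by (R)-3-hydroxy-2-methylpropanoic acid. C4 on C5 and C11 on C7 lie on the top face with the vinyl group, whereas the C10 methyl group, O6 and O8 lie on the bottom face. In the chair this makes every substituent on C5–C8 equatorial and trans to its neighbours, the methyl group equatorial, and the vinyl group axial and cis to the alkenyl group on C5. Sensitive features are the α-methylene lactone (a Michael acceptor), possible lactone migration from O6 to a free O8, the β-hydroxy ester side chain with its epimerisable α-centre, the 1,5-diene, and two primary alcohols that must end up free next to an acylated secondary one. The difficulty lies in the quaternary centre C10 next to C5 with the two alkenyl groups cis, in three further contiguous centres, and in the axial vinyl group, which shields the top face of C6 from which a hydride would have to arrive to give the equatorial O6. The strategy rests on one feature: C1=C2 and C3=C4 sit cis on the C5–C10 edge, so C1–C2–C3–C4 can be read as an opened cyclobutene whose carbons C1 and C4 were once bonded to each other and to C10 and C5, that is, as a bicyclo[2.2.0]hexane fused to the cyclohexane.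

## Retrosynthetic reasoning

**26 ⇒ 25 ⇒ 21 + 24.** The two O–Si bonds of 25 are cut first, then the ester bond between O8 and the side-chain carbonyl. The acyl group goes on late because its α-stereocentre and β-oxygen would not survive enolate chemistry. This gives alcohol 21 and acid 24, which comes in two steps from the commercial hydroxy ester 22 through 23 with its stereocentre untouched. The forward esterification must leave the α-methylene lactone and the α-centre of 24 alone, and the final desilylation must free both primary alcohols without base.

**21 ⇒ 20 ⇒ 17.** O8 is unmasked from the TBS ether 20 while the TBDPS ether on O15 stays; the two silyl groups differ in acid stability. The C11=C13 bond of 20 is then cut back to the saturated lactone 17 (through 18 and 19). Methylenation waits until the lactone exists because the exocyclic acceptor would not survive the earlier reductions and enolate steps.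

**17 ⇒ 15.** The O6–C12 and C6–H bonds are cut: 17 is the cyclised form of hydroxy ester 16, the reduction product of ketone 15. This turns the C6 problem into one of thermodynamics, since O6 must end up equatorial and trans to both neighbours. Because the axial vinyl group blocks the path of a hydride to that face, an electron-transfer reduction is planned. The C6 carbonyl is also the handle for C7 and the carbonyl of the photochemical step.

**15 ⇒ 14.** C1 is rejoined to C4 and C2 to C3, folding both alkenyl groups back into a bicyclo[2.2.0]hexane fused at C5–C10. The forward reaction is a strain-driven isomerisation that loses no atoms and delivers both alkenes at once, cis, with no olefination. It must run without epimerising C5 or C7.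

**14 ⇒ 12 + 13.** The C7–C11 bond is cut next to the ketone. It is cut on the tricycle and not on 15, because in 12 only C7 can be enolised (C5 is a ring-fusion methine between two quaternary carbons), whereas after ring opening C5–H would be both α to the ketone and allylic. Bromo ester 13 brings C11 and C12.

**12 ⇒ 9 (through 11 and 10).** These are changes of oxidation level and protection at C15 and C6: the ester of 9 is reduced together with the ketone, the primary alcohol of 10 is silylated, and C6 is reoxidised. The detour is accepted because the C15 ester has done its work once the photoadduct exists. After ring opening it would be an acrylate that competes with C12 for O6 and cannot be reduced beside a lactone.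

**9 ⇒ 5 + 8.** The C1–C10 and C4–C5 bonds are cut, the retron of an enone–alkene [2+2] photocycloaddition. No other disconnection removes the quaternary centre, the C5 centre and all four alkene carbons C1–C4 in one step and leaves two small pieces. The ester on 8 must steer C4 to C5 and C1 to C10, and the single stereocentre of 5 (C8) must send the cyclobutene to the opposite face.

**5 ⇒ 3 ⇒ 2 ⇒ 1.** The C5=C10 bond of the enone is an aldol-condensation retron. Cutting it gives the symmetric dione 3, in which C8 is not yet a stereocentre, so absolute configuration is introduced by a catalyst that tells the two acetonyl arms apart. Dione 3 comes from 1 by silylation (2) and oxidation of both terminal alkenes to methyl ketones.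

**8 ⇒ 7 ⇒ 6.** The strained, polymerisable ester is made just before use from bromo ester 6 by elimination and saponification to acid 7 and re-esterification.

## Alternatives that were turned down

**Alternative 1:** The C6–C7 bond is disconnected in an open-chain precursor. In the forward step CrCl2 (divalent chromium) would turn the allylic bromide end of a 2-(bromomethyl)acrylate unit into an allylchromium species that adds through its γ-carbon C7 to a C6 aldehyde. This would close the carbocycle and give cyclohexanol A1 with the C11=C13 methylene and the C12 ester already in place.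
- For: C6 and C7 are set together, the hydroxyl and the acrylate arise ready to lactonise, and neither a ketone reduction at C6 nor a separate methylenation is needed. The chromium reagent tolerates esters and silyl ethers.
- Against: all the difficulty moves into the acyclic precursor of A1, which must already hold the quaternary C10 next to C5, and the remote C8, as defined centres before any ring exists. Its aldehyde α-carbon C5 is also allylic, so it is prone to epimerise and to slip into conjugation. The ring closure must pick one of four C6/C7 arrangements through a cyclic transition state that is hard to predict with a quaternary neighbour.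
- Comparison: on the lactone this alternative is stronger, being shorter and free of the C6 reduction problem. The chosen strategy offers in its place a ring, the quaternary centre and the cis-dialkenyl array in one step from two small components, with the cis relation enforced by ring fusion and not by acyclic stereocontrol, and a shorter route overall.

**Alternative 2:** C5–C10 and C6–C7 are disconnected as a Diels–Alder reaction. A cyclohexa-1,3-diene (C10=C1–C11=C7) would react with an (E)-β-silyloxy enone (C5=C6) tethered through silicon to O8, giving the bicyclo[2.2.2]octene A2 with a six-membered siladioxane ring. The C1=C11 bridge would be cleaved afterwards.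
- For: four ring centres (C5, C6, C7, C10) come from one suprafacial step, the trans C5/C6 relation follows from the E alkene, O6 is present as oxygen from the start, and the tether from O8 fixes the face. That is tighter stereocontrol than the 1,3-induction on which the photocycloaddition relies, and on this point the alternative is stronger.
- Against: the diene end C10 is fully substituted and the dienophile is a push–pull alkene of low reactivity, so the quaternary centre would have to be forced thermally, under conditions that threaten the silyl acetal tether and the diene (hydrogen shifts, aromatisation). After the cycloaddition the bridge alkene must be cleaved and three carbonyl groups (at C1, C4 and C11) converted into alkenes next to the epimerisable C5 and C7, and C12 must be oxidised.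
- Comparison: the chosen route forms the quaternary centre photochemically, where substitution at the β-carbon is tolerated, and obtains both alkenes directly from the cycloreversion, in fewer steps. It pays with a less direct control of C6.

**Alternative 3:** C7–C11 is disconnected late. Rh2(OAc)4 would decompose a diazophosphonoacetate on O6, and the rhodium carbenoid would insert into the equatorial C7–H bond (1,5-insertion) to give the trans-fused α-phosphono lactone A3. A Horner–Wadsworth–Emmons reaction with formaldehyde would then install C13.
- For: the lactone is made in one C–H functionalisation on a ring that already carries O6 correctly, even with the O8 side chain attached, and the methylenation is one mild step. This endgame is shorter than the alkylation, reduction and Mannich sequence chosen here, and on this point the alternative is stronger.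
- Against: the step does not touch the real problem, since the cyclohexane with C5, C6, C8 and C10 must come from elsewhere. The carbenoid also has choices: cyclopropanation of the C10 vinyl group, insertion into the tertiary C5–H bond (also a 1,5-position), and a C7–H bond deactivated by the acyloxy group on C8. C4 has to be masked as a ketal in A3, so one more olefination follows.
- Comparison: the chosen strategy spends its key step on the hard part (quaternary centre, cis alkenyl groups) and uses ionic chemistry at C7 on a substrate where only one site can react. It accepts a longer lactone endgame.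

Key step: step 6

Remark on the chemistry: which of the two pseudo-enantiomeric cinchona-derived primary amines gives the (S)-enone 5 cannot be read from the structures alone. The quinine-derived amine is written in step 3; if it favours the (R)-enone, the quinidine-derived amine is used instead and nothing else changes.

## Route

**Step 1**
Reactants: 1 hepta-1,6-dien-4-ol
Product: 2 4-(tert-butyldimethylsilyloxy)hepta-1,6-diene
Conditions: TBSCl, imidazole, DMF, rt
Reagents that add atoms: tert-butyldimethylsilyl chloride, CC(C)(C)[Si](C)(C)Cl
Why: Imidazole-promoted silylation of a secondary alcohol; the carbinol carbon carries two identical allyl arms and is not yet a stereocentre.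

**Step 2**
Reactants: 2 4-(tert-butyldimethylsilyloxy)hepta-1,6-diene
Product: 3 4-(tert-butyldimethylsilyloxy)heptane-2,6-dione
Conditions: PdCl2 (10 mol%), CuCl, O2 (1 atm), DMF/H2O, rt
Reagents that add atoms: water, O
Why: Twofold Wacker oxidation; Markovnikov hydroxypalladation of each terminal alkene gives the methyl ketones, while CuCl and O2 return zerovalent palladium to the divalent state. The silyl ether should survive the near-neutral medium.

**Step 3**
Reactants: 3 4-(tert-butyldimethylsilyloxy)heptane-2,6-dione
Product: 5 (S)-5-(tert-butyldimethylsilyloxy)-3-methylcyclohex-2-en-1-one, via aldol ketol 4 (not isolated)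
Conditions: 9-amino-9-deoxy-epi-quinine (20 mol%), AcOH (40 mol%), toluene, −15 °C to rt
Reagents that add atoms: none
Why: Primary-amine-catalysed desymmetrising intramolecular aldol condensation of a 4-substituted heptane-2,6-dione: the enamine of one acetonyl arm adds to the other ketone (six-membered ring) and ketol 4 loses water. The chiral amine and its acid partner choose between the enantiotopic arms, which sets C8. Low temperature is meant to hold back loss of silanol from the β-silyloxy ketone.

**Step 4**
Reactants: 6 ethyl 1-bromocyclobutane-1-carboxylate
Product: 7 cyclobut-1-ene-1-carboxylic acid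
Conditions: KOH, toluene, reflux; then HCl (aq) on work-up
Reagents that add atoms: potassium hydroxide, [K+].[OH-]
Why: Dehydrobromination (E2) of the tertiary α-bromo ester together with saponification; the only β-hydrogens are ring hydrogens, so the endocyclic alkene is the only elimination product.

**Step 5**
Reactants: 7 cyclobut-1-ene-1-carboxylic acid
Product: 8 methyl cyclobut-1-ene-1-carboxylate
Conditions: MeI, K2CO3, DMF, 0 °C to rt
Reagents that add atoms: iodomethane, CI
Why: O-Alkylation of the carboxylate (SN2) avoids acid and heat, to which the strained, polymerisable acrylate is sensitive; the ester is used at once.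

**Step 6**
Reactants: 5 (S)-5-(tert-butyldimethylsilyloxy)-3-methylcyclohex-2-en-1-one; 8 methyl cyclobut-1-ene-1-carboxylate
Product: 9 methyl 9-(tert-butyldimethylsilyloxy)-1-methyl-7-oxotricyclo[4.4.0.0^2,5]decane-5-carboxylate (cis-anti-cis head-to-head photoadduct; the methyl and silyloxy groups lie on the face of the six-membered ring opposite the four-membered rings; in elemane numbering the ketone is C6 and the ester C15)
Conditions: hν (medium-pressure Hg lamp, uranium-glass filter, λ > 350 nm), 8 (5 equiv.), degassed CH2Cl2, −40 °C
Reagents that add atoms: none
Why: Light above 350 nm excites only the enone (n→π*), which crosses to its twisted triplet and attacks the ground-state cyclobutene; this is the enone–alkene [2+2] photocycloaddition, here with a cyclobutene-1-carboxylate as partner, a known pairing for 3-alkylcyclohexenones. The first bond joins the β-carbon C10 to the unsubstituted cyclobutene carbon C1, because the resulting 1,4-biradical then has one centre next to the ketone (C5) and the other next to the ester (C4). After spin inversion these centres combine (C4–C5), so the four-membered ring closes stepwise by radical recombination and the head-to-head constitution follows from the ester. The new cyclobutane can only be fused cis to the six-membered ring, which fixes C5 relative to C10; a trans fusion, should it arise, relaxes by epimerisation at C5 (α to the ketone) on neutral Al2O3 during purification. C10 is set by bonding to the half-chair enone on the face opposite the pseudo-equatorial C8 silyloxy group, the same axial trajectory that governs conjugate additions to 5-substituted cyclohexenones. C1 and C4 are cis because they come from a ring alkene, and the second four-membered ring turns away from the six-membered ring for steric reasons. What the route needs from this step is the head-to-head regiochemistry and the C10 face, since C1 and C4 become sp2 again in step 11; the ester secures the first and the C8 substituent the second. The excess of 8 and the low temperature are meant to outrun enone dimerisation and polymerisation of the cyclobutene.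

**Step 7**
Reactants: 9 photoadduct keto ester
Product: 10 9-(tert-butyldimethylsilyloxy)-5-(hydroxymethyl)-1-methyltricyclo[4.4.0.0^2,5]decan-7-ol (C6 carbinol configuration not controlled)
Conditions: LiAlH4, THF, 0 °C to rt
Reagents that add atoms: none
Why: Hydride reduction of the neopentyl ester and the ketone. The C6 configuration is irrelevant because C6 is reoxidised in step 9. C15 is brought to the alcohol level here, before it can become an acrylate.

**Step 8**
Reactants: 10 tricyclic diol
Product: 11 9-(tert-butyldimethylsilyloxy)-5-[(tert-butyldiphenylsilyloxy)methyl]-1-methyltricyclo[4.4.0.0^2,5]decan-7-ol (C6 epimers)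
Conditions: TBDPSCl, imidazole, DMF, 0 °C
Reagents that add atoms: tert-butyl(chloro)diphenylsilane, CC(C)(C)[Si](Cl)(c1ccccc1)c2ccccc2
Why: The bulky chlorosilane should silylate the primary hydroxyl and leave the flanked secondary C6 hydroxyl. TBDPS is chosen because it outlasts the later acidic removal of the TBS group on O8.

**Step 9**
Reactants: 11 mono-protected diol
Product: 12 9-(tert-butyldimethylsilyloxy)-5-[(tert-butyldiphenylsilyloxy)methyl]-1-methyltricyclo[4.4.0.0^2,5]decan-7-one (ring stereochemistry as in 9)
Conditions: Dess–Martin periodinane, pyridine, CH2Cl2, rt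
Reagents that add atoms: none
Why: Dess–Martin oxidation of the secondary alcohol under buffered, non-enolising conditions regenerates the C6 ketone without touching the silyl ethers or the strained rings.

**Step 10**
Reactants: 12 tricyclic ketone; 13 methyl bromoacetate
Product: 14 methyl 2-[9-(tert-butyldimethylsilyloxy)-5-[(tert-butyldiphenylsilyloxy)methyl]-1-methyl-7-oxotricyclo[4.4.0.0^2,5]dec-8-yl]acetate (new C7 substituent on the top face, trans to O8)
Conditions: LiN(i-Pr)2 (LDA), THF, −78 °C; then 13, DMPU, −78 to −40 °C
Reagents that add atoms: none
Why: Kinetic enolisation can occur only at C7, because C5 is a ring-fusion methine between two quaternary carbons; the lithium enolate is then alkylated (SN2) by the reactive α-bromo ester. The electrophile enters anti to the adjacent C8 silyloxy group, giving the trans arrangement, which is also the more stable one at this epimerisable centre.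

**Step 11**
Reactants: 14 alkylated tricyclic ketone
Product: 15 methyl 2-[6-(tert-butyldimethylsilyloxy)-3-{3-(tert-butyldiphenylsilyloxy)prop-1-en-2-yl}-4-ethenyl-4-methyl-2-oxocyclohexyl]acetate (cyclohexyl C1 = C7, C2 = C6, C3 = C5, C4 = C10, C6 = C8; vinyl, C5 alkenyl and C7 side chain on the top face, methyl and O8 on the bottom face)
Conditions: o-dichlorobenzene (degassed), BHT (cat.), 200 °C, sealed base-washed tube
Reagents that add atoms: none
Why: Thermal cycloreversion of a bicyclo[2.2.0]hexane to a hexa-1,5-diene: the strained central C1–C4 bond breaks and the cyclohexane-1,4-diyl cleaves C2–C3, releasing the C1=C2 vinyl group on C10 and the C3=C4 alkene on C5. C5 and C10 are not involved and keep the cis relation fixed in step 6. If the diyl opens the ten-membered 1,5-diene instead, its Cope rearrangement through a chair with the C8 silyloxy group equatorial should lead to the same ketone.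

**Step 12**
Reactants: 15 divinyl keto ester
Product: 17 4-(tert-butyldimethylsilyloxy)-7-[3-(tert-butyldiphenylsilyloxy)prop-1-en-2-yl]-6-ethenyl-6-methylhexahydro-1-benzofuran-2(3H)-one (trans-fused lactone; O6 on the bottom face), via hydroxy ester 16 (not isolated)
Conditions: SmI2, H2O, THF, 0 °C; then PPTS (cat.), toluene, 60 °C
Reagents that add atoms: none
Why: Single-electron reduction by divalent samarium: the ketyl and the organosamarium that follows settle with the bulky oxygen equatorial before protonation at carbon, so the thermodynamically preferred bottom-face alcohol is expected. A hydride would have to pass the axial C10 vinyl group to give the same result. Hydroxy ester 16 has O6 and the C7 side chain trans-diequatorial and closes to the γ-lactone by acyl substitution.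

**Step 13**
Reactants: 17 trans-fused lactone
Product: 18 3-[(dimethylamino)methyl] derivative of 17 (C11 epimers)
Conditions: LiN(i-Pr)2 (LDA), THF, −78 °C; then CH2=NMe2+ I−, −78 °C to rt
Reagents that add atoms: N,N-dimethylmethyleneiminium iodide, C=[N+](C)C.[I-]
Why: Mannich reaction of the lactone enolate with the preformed iminium salt; C11 is the only acidic position and its configuration does not matter.

**Step 14**
Reactants: 18 Mannich base
Product: 20 4-(tert-butyldimethylsilyloxy)-7-[3-(tert-butyldiphenylsilyloxy)prop-1-en-2-yl]-6-ethenyl-6-methyl-3-methylidenehexahydro-1-benzofuran-2(3H)-one, via trimethylammonium iodide 19 (not isolated)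
Conditions: MeI, THF, rt; then NaHCO3 (aq), EtOAc, rt
Reagents that add atoms: none
Why: N-Methylation turns the amine into a leaving group, and mild base removes the acidic C11 proton with loss of trimethylamine (E1cB-type elimination) to give the exocyclic methylene. No stereocentre is affected.

**Step 15**
Reactants: 20 α-methylene lactone
Product: 21 7-[3-(tert-butyldiphenylsilyloxy)prop-1-en-2-yl]-6-ethenyl-4-hydroxy-6-methyl-3-methylidenehexahydro-1-benzofuran-2(3H)-one
Conditions: HF (48% aq), MeCN, 0 °C
Reagents that add atoms: none
Why: Acidic fluoride cleavage distinguishes the TBS ether from the much more acid-stable TBDPS ether. The acidic medium keeps O8 protonated, which should hold back migration of the lactone to O8.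

**Step 16**
Reactants: 22 methyl (R)-3-hydroxy-2-methylpropanoate
Product: 23 methyl (R)-3-(tert-butyldiphenylsilyloxy)-2-methylpropanoate
Conditions: TBDPSCl, imidazole, DMF, rt
Reagents that add atoms: tert-butyl(chloro)diphenylsilane, CC(C)(C)[Si](Cl)(c1ccccc1)c2ccccc2
Why: Silylation of the primary alcohol; the stereocentre is not involved.

**Step 17**
Reactants: 23 silyl ether ester
Product: 24 (R)-3-(tert-butyldiphenylsilyloxy)-2-methylpropanoic acid
Conditions: LiOH, THF/MeOH/H2O, 0 °C; then HCl (aq) to pH 3
Reagents that add atoms: lithium hydroxide, [Li+].[OH-]
Why: Saponification in the cold; once the carboxylate has formed the α-centre resists enolisation, so the configuration should be retained.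

**Step 18**
Reactants: 21 C8 alcohol; 24 (R)-3-(tert-butyldiphenylsilyloxy)-2-methylpropanoic acid
Product: 25 bis-silyl ether of 26: the O8 ester of 21 with 24
Conditions: N,N'-diisopropylcarbodiimide, DMAP (cat.), CH2Cl2, 0 °C to rt
Reagents that add atoms: none
Why: Steglich esterification of the equatorial C8 alcohol; the C–O8 bond is not broken, so C8 keeps its configuration. The neutral, cold conditions are chosen to avoid epimerising the α-methyl centre of the acid.

**Step 19**
Reactants: 25 bis-silyl ether
Product: 26 (3aR,4S,6R,7R,7aR)-6-ethenyl-7-(3-hydroxyprop-1-en-2-yl)-6-methyl-3-methylidene-2-oxooctahydro-1-benzofuran-4-yl (2R)-3-hydroxy-2-methylpropanoate (CNP0133858.4)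
Conditions: HF·pyridine, pyridine, THF, 0 °C to rt
Reagents that add atoms: none
Why: Fluoride cleavage of both primary TBDPS ethers under buffered, weakly acidic conditions, which the α-methylene lactone and the β-hydroxy ester should tolerate.

## Compound list

1 | hepta-1,6-dien-4-ol | C=CCC(O)CC=C | starting material
2 | 4-(tert-butyldimethylsilyloxy)hepta-1,6-diene | C=CCC(O[Si](C)(C)C(C)(C)C)CC=C | intermediate
3 | 4-(tert-butyldimethylsilyloxy)heptane-2,6-dione | CC(=O)CC(O[Si](C)(C)C(C)(C)C)CC(C)=O | intermediate
4 | (5S)-5-(tert-butyldimethylsilyloxy)-3-hydroxy-3-methylcyclohexan-1-one (C3 epimers; aldol ketol) | CC1(O)CC(=O)C[C@@H](O[Si](C)(C)C(C)(C)C)C1 | intermediate (not isolated)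
5 | (S)-5-(tert-butyldimethylsilyloxy)-3-methylcyclohex-2-en-1-one | CC1=CC(=O)C[C@@H](O[Si](C)(C)C(C)(C)C)C1 | intermediate
6 | ethyl 1-bromocyclobutane-1-carboxylate | CCOC(=O)C1(Br)CCC1 | starting material
7 | cyclobut-1-ene-1-carboxylic acid | OC(=O)C1=CCC1 | intermediate
8 | methyl cyclobut-1-ene-1-carboxylate | COC(=O)C1=CCC1 | intermediate
9 | methyl 9-(tert-butyldimethylsilyloxy)-1-methyl-7-oxotricyclo[4.4.0.0^2,5]decane-5-carboxylate (cis-anti-cis photoadduct) | C[C@]12C[C@H](O[Si](C)(C)C(C)(C)C)CC(=O)[C@H]1[C@]3(C(=O)OC)CC[C@H]23 | intermediate
10 | 9-(tert-butyldimethylsilyloxy)-5-(hydroxymethyl)-1-methyltricyclo[4.4.0.0^2,5]decan-7-ol (C6 carbinol epimers) | C[C@]12C[C@H](O[Si](C)(C)C(C)(C)C)CC(O)[C@H]1[C@]3(CO)CC[C@H]23 | intermediate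
11 | 9-(tert-butyldimethylsilyloxy)-5-[(tert-butyldiphenylsilyloxy)methyl]-1-methyltricyclo[4.4.0.0^2,5]decan-7-ol (C6 carbinol epimers) | C[C@]12C[C@H](O[Si](C)(C)C(C)(C)C)CC(O)[C@H]1[C@]3(CO[Si](c4ccccc4)(c5ccccc5)C(C)(C)C)CC[C@H]23 | intermediate
12 | 9-(tert-butyldimethylsilyloxy)-5-[(tert-butyldiphenylsilyloxy)methyl]-1-methyltricyclo[4.4.0.0^2,5]decan-7-one | C[C@]12C[C@H](O[Si](C)(C)C(C)(C)C)CC(=O)[C@H]1[C@]3(CO[Si](c4ccccc4)(c5ccccc5)C(C)(C)C)CC[C@H]23 | intermediate
13 | methyl bromoacetate | COC(=O)CBr | starting material
14 | methyl 2-[9-(tert-butyldimethylsilyloxy)-5-[(tert-butyldiphenylsilyloxy)methyl]-1-methyl-7-oxotricyclo[4.4.0.0^2,5]dec-8-yl]acetate | C[C@]12C[C@H](O[Si](C)(C)C(C)(C)C)[C@@H](CC(=O)OC)C(=O)[C@H]1[C@]3(CO[Si](c4ccccc4)(c5ccccc5)C(C)(C)C)CC[C@H]23 | intermediate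
15 | methyl 2-[6-(tert-butyldimethylsilyloxy)-3-{3-(tert-butyldiphenylsilyloxy)prop-1-en-2-yl}-4-ethenyl-4-methyl-2-oxocyclohexyl]acetate | C=C[C@@]1(C)C[C@H](O[Si](C)(C)C(C)(C)C)[C@@H](CC(=O)OC)C(=O)[C@H]1C(=C)CO[Si](c2ccccc2)(c3ccccc3)C(C)(C)C | intermediate
16 | methyl 2-[6-(tert-butyldimethylsilyloxy)-3-{3-(tert-butyldiphenylsilyloxy)prop-1-en-2-yl}-4-ethenyl-2-hydroxy-4-methylcyclohexyl]acetate (hydroxyl equatorial, bottom face) | C=C[C@@]1(C)C[C@H](O[Si](C)(C)C(C)(C)C)[C@@H](CC(=O)OC)[C@H](O)[C@H]1C(=C)CO[Si](c2ccccc2)(c3ccccc3)C(C)(C)C | intermediate (not isolated)
17 | 4-(tert-butyldimethylsilyloxy)-7-[3-(tert-butyldiphenylsilyloxy)prop-1-en-2-yl]-6-ethenyl-6-methylhexahydro-1-benzofuran-2(3H)-one (trans-fused) | C=C[C@@]1(C)C[C@H](O[Si](C)(C)C(C)(C)C)[C@H]2CC(=O)O[C@@H]2[C@H]1C(=C)CO[Si](c3ccccc3)(c4ccccc4)C(C)(C)C | intermediate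
18 | 3-[(dimethylamino)methyl] derivative of 17 (C11 epimers) | C=C[C@@]1(C)C[C@H](O[Si](C)(C)C(C)(C)C)[C@H]2C(CN(C)C)C(=O)O[C@@H]2[C@H]1C(=C)CO[Si](c3ccccc3)(c4ccccc4)C(C)(C)C | intermediate
19 | 3-[(trimethylammonio)methyl] derivative of 17, iodide (C11 epimers) | C=C[C@@]1(C)C[C@H](O[Si](C)(C)C(C)(C)C)[C@H]2C(C[N+](C)(C)C)C(=O)O[C@@H]2[C@H]1C(=C)CO[Si](c3ccccc3)(c4ccccc4)C(C)(C)C.[I-] | intermediate (not isolated)
20 | 4-(tert-butyldimethylsilyloxy)-7-[3-(tert-butyldiphenylsilyloxy)prop-1-en-2-yl]-6-ethenyl-6-methyl-3-methylidenehexahydro-1-benzofuran-2(3H)-one | C=C[C@@]1(C)C[C@H](O[Si](C)(C)C(C)(C)C)[C@H]2C(=C)C(=O)O[C@@H]2[C@H]1C(=C)CO[Si](c3ccccc3)(c4ccccc4)C(C)(C)C | intermediate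
21 | 7-[3-(tert-butyldiphenylsilyloxy)prop-1-en-2-yl]-6-ethenyl-4-hydroxy-6-methyl-3-methylidenehexahydro-1-benzofuran-2(3H)-one | C=C[C@@]1(C)C[C@H](O)[C@H]2C(=C)C(=O)O[C@@H]2[C@H]1C(=C)CO[Si](c3ccccc3)(c4ccccc4)C(C)(C)C | intermediate
22 | methyl (R)-3-hydroxy-2-methylpropanoate | COC(=O)[C@H](C)CO | starting material
23 | methyl (R)-3-(tert-butyldiphenylsilyloxy)-2-methylpropanoate | COC(=O)[C@H](C)CO[Si](c1ccccc1)(c2ccccc2)C(C)(C)C | intermediate
24 | (R)-3-(tert-butyldiphenylsilyloxy)-2-methylpropanoic acid | OC(=O)[C@H](C)CO[Si](c1ccccc1)(c2ccccc2)C(C)(C)C | intermediate
25 | bis(tert-butyldiphenylsilyl) ether of 26 (O15 and side-chain O3') | C=C[C@@]1(C)C[C@H](OC(=O)[C@H](C)CO[Si](c3ccccc3)(c4ccccc4)C(C)(C)C)[C@H]2C(=C)C(=O)O[C@@H]2[C@H]1C(=C)CO[Si](c5ccccc5)(c6ccccc6)C(C)(C)C | intermediate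
26 | (3aR,4S,6R,7R,7aR)-6-ethenyl-7-(3-hydroxyprop-1-en-2-yl)-6-methyl-3-methylidene-2-oxooctahydro-1-benzofuran-4-yl (2R)-3-hydroxy-2-methylpropanoate | C=C[C@@]1(C)C[C@H](OC(=O)[C@H](C)CO)[C@H]2C(=C)C(=O)O[C@@H]2[C@H]1C(=C)CO | target

## Step count and least certain steps

Total: 19 steps. Longest linear sequence: 15 steps (1–3, 6–15, 18, 19). The least certain steps are the key step 6 and steps 11, 12, 10, 3 and 15.

**Step 6 (key step).** The most likely failure is incomplete control of the face at C10, since induction comes from a centre two atoms away. Head-to-tail adducts, enone dimerisation and polymerisation of 8 may also lower the throughput.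

The fallback forms the same two bonds one after the other and sets out from 5. Copper-catalysed conjugate addition of CH2=CHMgBr (CuBr·SMe2, TMSCl, THF, −78 °C), which should occur trans to the C8 silyloxy group, gives the trimethylsilyl enol ether F1. Its lithium enolate, released with MeLi, is coupled under palladium catalysis (Pd2(dba)3, P(t-Bu)3) with the 2-bromoallyl silyl ether F2 (from 2-bromoprop-2-en-1-ol and TBDPSCl) to give the 2-alkenyl ketone F3, whose C5 epimers can be equilibrated and separated. Deprotonation at the less hindered C7 with LDA and alkylation with 13 then give 15, where the route is rejoined.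

**Step 11.** The ring opening may stop partly at the ten-membered 1,5-diene if the Cope equilibrium does not lie fully on the side of the six-membered ring. The hot ketone may also epimerise at C5 or lose silanol from the β-silyloxy ketone.

The fallback moves the thermolysis to a stage without a ketone and sets out from 11. Heating under the same conditions gives the divinyl alcohol F4, Dess–Martin oxidation gives ketone F3, and alkylation at C7 with LDA and 13 returns to 15.

**Step 12.** The reduction may not deliver the equatorial alcohol cleanly if protonation of the organosamarium is faster than its equilibration. Over-reduction of the ester is a lesser risk.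

The fallback accepts the other epimer and inverts it; it sets out from 15. LiBH(s-Bu)3 attacks from the open equatorial side and gives, after closure, the cis-fused lactone F5. LiOH opens it to the hydroxy acid F6, which is acidified cold and used at once. Mitsunobu lactonisation (PPh3, diisopropyl azodicarboxylate) closes the ring with inversion at C6 and gives 17.

**Step 10.** The C7 enolate carries the silyloxy group on its β-carbon and may expel silanolate (E1cB) before it is alkylated; double alkylation is a lesser risk.

The fallback avoids a free enolate at higher temperature and sets out from 12. Soft enolisation (TMSOTf, Et3N) gives the silyl enol ether F7. Copper-catalysed cyclopropanation with methyl diazoacetate (Cu(acac)2) gives the siloxycyclopropane ester F8. Mild fluoride (Et3N·3HF) opens it to the γ-keto ester 14, with C7 set under thermodynamic control.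

**Step 3.** The amine catalyst may trigger β-elimination of the silyloxy group, followed by aromatisation of the product, or may give incomplete enantiocontrol with an oxygen substituent at C4 of the dione.

The fallback gives up catalytic desymmetrisation and sets out from 3. Pyrrolidine and AcOH give the racemic enone F8', named here racemic enone F9, which is resolved by preparative chromatography on a chiral stationary phase into 5 and the unwanted (R)-enone F10.

**Step 15.** The TBDPS ether may be lost as well, or the freed O8 may attack the lactone.

The fallback removes both silyl groups and sets out from 20. HF·pyridine in excess gives diol F11, and the primary allylic hydroxyl is then silylated selectively (TBDPSCl, imidazole, −20 °C) to give 21.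

## Further compounds

F1 | step 6 | {[5-(tert-butyldimethylsilyloxy)-3-ethenyl-3-methylcyclohex-1-en-1-yl]oxy}trimethylsilane (vinyl trans to the silyloxy group) | C=C[C@@]1(C)C[C@H](O[Si](C)(C)C(C)(C)C)CC(O[Si](C)(C)C)=C1
F2 | step 6 | [(2-bromoprop-2-en-1-yl)oxy](tert-butyl)diphenylsilane | C=C(Br)CO[Si](c1ccccc1)(c2ccccc2)C(C)(C)C
F3 | step 6 | 5-(tert-butyldimethylsilyloxy)-2-[3-(tert-butyldiphenylsilyloxy)prop-1-en-2-yl]-3-ethenyl-3-methylcyclohexan-1-one (alkenyl groups cis) | C=C[C@@]1(C)C[C@H](O[Si](C)(C)C(C)(C)C)CC(=O)[C@H]1C(=C)CO[Si](c2ccccc2)(c3ccccc3)C(C)(C)C
F4 | step 11 | 5-(tert-butyldimethylsilyloxy)-2-[3-(tert-butyldiphenylsilyloxy)prop-1-en-2-yl]-3-ethenyl-3-methylcyclohexan-1-ol (carbinol epimers) | C=C[C@@]1(C)C[C@H](O[Si](C)(C)C(C)(C)C)CC(O)[C@H]1C(=C)CO[Si](c2ccccc2)(c3ccccc3)C(C)(C)C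
F5 | step 12 | cis-fused C6 epimer of lactone 17 (O6 on the top face) | C=C[C@@]1(C)C[C@H](O[Si](C)(C)C(C)(C)C)[C@H]2CC(=O)O[C@H]2[C@H]1C(=C)CO[Si](c3ccccc3)(c4ccccc4)C(C)(C)C
F6 | step 12 | 2-[6-(tert-butyldimethylsilyloxy)-3-{3-(tert-butyldiphenylsilyloxy)prop-1-en-2-yl}-4-ethenyl-2-hydroxy-4-methylcyclohexyl]acetic acid (hydroxyl axial, top face) | C=C[C@@]1(C)C[C@H](O[Si](C)(C)C(C)(C)C)[C@@H](CC(=O)O)[C@@H](O)[C@H]1C(=C)CO[Si](c2ccccc2)(c3ccccc3)C(C)(C)C
F7 | step 10 | trimethylsilyl enol ether of 12 (C6=C7) | C[C@]12C[C@H](O[Si](C)(C)C(C)(C)C)C=C(O[Si](C)(C)C)[C@H]1[C@]3(CO[Si](c4ccccc4)(c5ccccc5)C(C)(C)C)CC[C@H]23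
F8 | step 10 | methyl siloxycyclopropanecarboxylate from F7 (cyclopropane across C6–C7; new centres not controlled) | C[C@]12C[C@H](O[Si](C)(C)C(C)(C)C)C4C(C(=O)OC)C4(O[Si](C)(C)C)[C@H]1[C@]3(CO[Si](c5ccccc5)(c6ccccc6)C(C)(C)C)CC[C@H]23
F9 | step 3 | racemic 5-(tert-butyldimethylsilyloxy)-3-methylcyclohex-2-en-1-one | CC1=CC(=O)CC(O[Si](C)(C)C(C)(C)C)C1
F10 | step 3 | (R)-5-(tert-butyldimethylsilyloxy)-3-methylcyclohex-2-en-1-one | CC1=CC(=O)C[C@H](O[Si](C)(C)C(C)(C)C)C1
F11 | step 15 | 6-ethenyl-4-hydroxy-7-(3-hydroxyprop-1-en-2-yl)-6-methyl-3-methylidenehexahydro-1-benzofuran-2(3H)-one | C=C[C@@]1(C)C[C@H](O)[C@H]2C(=C)C(=O)O[C@@H]2[C@H]1C(=C)CO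
A1 | alternative 1 | cyclohexanol bearing the acrylate at C7 (O8 triethylsilyl, O15 TBS) | C=C[C@@]1(C)C[C@H](O[Si](CC)(CC)CC)[C@@H](C(=C)C(=O)OC)[C@H](O)[C@H]1C(=C)CO[Si](C)(C)C(C)(C)C
A2 | alternative 2 | bicyclo[2.2.2]octene siladioxane Diels–Alder adduct | C[C@@]12C[C@H](O[Si]3(C(C)C)C(C)C)[C@@H](C(COCc4ccc(OC)cc4)=C1)[C@H](O3)[C@H]2C(=O)CO[Si](C)(C)C(C)(C)C
A3 | alternative 3 | trans-fused α-(diethoxyphosphoryl) lactone (C11 epimers) | C=C[C@@]1(C)C[C@H](OC(=O)[C@H](C)CO[Si](C)(C)C(C)(C)C)[C@H]2C(P(=O)(OCC)OCC)C(=O)O[C@@H]2[C@H]1C3(CO[Si](C)(C)C(C)(C)C)OCCO3
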